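**Retrosynthetic overview**
1. Target ⇒ (MOM hydrolysis, ortho-lithiation/formylation, desilylation) a protected aryl-decalin; its C8 methyl comes from a C8 ketone (Wittig methylenation, face-selective hydrogenation), and its C9 quaternary centre and C1=C10 alkene come from deconjugative α-methylation of an α-(arylmethyl) octalone (drimane-type locants: C3 carbinol, C4 CMe2, C5/C10 ring fusion, C8 CHMe, C9 quaternary, C11 ArCH2).
2. Key disconnection: Robinson-type annulation of that octalone, i.e. intermolecular Michael addition (C5–C6) of a regiodefined ring A lithium enolate to an aryl-bearing α-silyl vinyl ketone, then aldol condensation (C9–C10).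
3. Enolate ⇐ Me2CuLi addition to (R)-4-silyloxy-3-methylcyclohexenone ⇐ CBS reduction ⇐ quinone monoketal of 4-methoxy-2-methylphenol; acceptor ⇐ 3,5-dihydroxybenzyl alcohol (ortho-lithiation/allylation, hydroboration, α-silylvinyl Grignard).
4. Ring order: the arene and carbocycle A are bought (A from the phenol); ring B is the only ring formed (annulation). Stereochemical relay: C3 (CBS) → C5 (Michael) → C9 (axial methylation) → C8 (hydrogenation).

Assumption: the target is the open hydroxy-aldehyde drawn, (3R,5R,8R,9S) in the locants above. Abbreviations in names: Ar = 4-(tert-butyldimethylsilyloxymethyl)-2,6-bis(methoxymethoxy)phenyl, TBS = tert-butyldimethylsilyl, MOM = methoxymethyl.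

**Route**

Step 1
Reactants: 1 4-methoxy-2-methylphenol
Product: 2 4,4-dimethoxy-2-methylcyclohexa-2,5-dien-1-one
Conditions: PhI(OAc)2, MeOH, 0 °C → rt
Reagents that add atoms: methanol, CO
Why: Oxidative dearomatisation of a para-methoxyphenol, in which methanol traps the phenoxenium ion at the methoxy-bearing carbon to give the quinone monoketal.

Step 2
Reactants: 2 4,4-dimethoxy-2-methylcyclohexa-2,5-dien-1-one
Product: 3 4,4-dimethoxy-2-methylcyclohex-2-en-1-one
Conditions: H2 (1 atm), RhCl(PPh3)3 (5 mol %), benzene, rt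
Reagents that add atoms: none
Why: Chemoselective homogeneous hydrogenation, since RhCl(PPh3)3 reduces the unhindered disubstituted enone alkene of a cross-conjugated dienone much faster than the methyl-bearing trisubstituted one, and no stereocentre is formed.

Step 3
Reactants: 3 4,4-dimethoxy-2-methylcyclohex-2-en-1-one
Product: 4 (1R)-4,4-dimethoxy-2-methylcyclohex-2-en-1-ol
Conditions: (S)-2-methyl-CBS-oxazaborolidine (10 mol %), BH3·SMe2, THF, −20 °C; MeOH, then aqueous work-up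
Reagents that add atoms: none
Why: Corey–Bakshi–Shibata reduction, in which the (S)-catalyst treats the alkenyl arm as the large group and delivers hydride to give the (R)-allylic alcohol (the future C3) in high ee.

Step 4
Reactants: 4 (1R)-4,4-dimethoxy-2-methylcyclohex-2-en-1-ol
Product: 5 tert-butyl{[(1R)-4,4-dimethoxy-2-methylcyclohex-2-en-1-yl]oxy}dimethylsilane
Conditions: TBSCl, imidazole, DMF, rt
Reagents that add atoms: tert-butyldimethylsilyl chloride, CC(C)(C)[Si](C)(C)Cl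
Why: Standard imidazole-promoted silylation of a secondary allylic alcohol, which leaves the carbinol configuration untouched.

Step 5
Reactants: 5 tert-butyl{[(1R)-4,4-dimethoxy-2-methylcyclohex-2-en-1-yl]oxy}dimethylsilane
Product: 6 (4R)-4-(tert-butyldimethylsilyloxy)-3-methylcyclohex-2-en-1-one
Conditions: oxalic acid, THF/H2O, rt
Reagents that add atoms: water, O
Why: Mild acid-catalysed ketal hydrolysis unmasks the enone without cleaving or eliminating the allylic silyl ether.

Step 6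
Reactants: 6 (4R)-4-(tert-butyldimethylsilyloxy)-3-methylcyclohex-2-en-1-one
Product: 7 tert-butyl{[(1R)-2,2-dimethyl-4-(trimethylsilyloxy)cyclohex-3-en-1-yl]oxy}dimethylsilane
Conditions: MeLi, CuBr·SMe2 (→ Me2CuLi), TMSCl, Et2O/THF, −78 → −30 °C; Et3N, cold NaHCO3 work-up
Reagents that add atoms: lithium dimethylcuprate, [Li+].C[Cu-]C; chlorotrimethylsilane, C[Si](C)(C)Cl
Why: TMSCl-accelerated organocuprate conjugate addition installs the second C4 methyl (gem-dimethyl, no new stereocentre) and traps the enolate regiospecifically as the enol ether toward C5.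

Step 7
Reactants: 8 3,5-dihydroxybenzyl alcohol
Product: 9 [3,5-bis(methoxymethoxy)phenyl]methanol
Conditions: MOMCl, K2CO3, acetone, 0 °C → rt
Reagents that add atoms: chloromethyl methyl ether, COCCl
Why: Williamson-type O-alkylation in which K2CO3 deprotonates only the phenols, so both phenolic oxygens are protected and the benzylic alcohol stays free.

Step 8
Reactants: 9 [3,5-bis(methoxymethoxy)phenyl]methanol
Product: 10 tert-butyl{[3,5-bis(methoxymethoxy)phenyl]methoxy}dimethylsilane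
Conditions: TBSCl, imidazole, CH2Cl2, rt
Reagents that add atoms: tert-butyldimethylsilyl chloride, CC(C)(C)[Si](C)(C)Cl
Why: Routine silylation of a primary alcohol, which also removes the alkoxide directing effect so that the next lithiation goes between the two MOM ethers.

Step 9
Reactants: 10 tert-butyl{[3,5-bis(methoxymethoxy)phenyl]methoxy}dimethylsilane
Product: 12 tert-butyl{[3,5-bis(methoxymethoxy)-4-(prop-2-en-1-yl)phenyl]methoxy}dimethylsilane, via aryllithium 11 (not isolated)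
Conditions: n-BuLi, THF, 0 °C; CuBr·SMe2 (10 mol %), allyl bromide, −78 °C → rt
Reagents that add atoms: allyl bromide, C=CCBr
Why: Directed ortho-metalation at the doubly activated position between the two MOM ethers, followed by copper-catalysed allylation of the aryllithium, places the three-carbon handle at the future benzylic position.

Step 10
Reactants: 12 tert-butyl{[3,5-bis(methoxymethoxy)-4-(prop-2-en-1-yl)phenyl]methoxy}dimethylsilane
Product: 14 3-Ar-propan-1-ol, via alkyl-9-BBN borane 13 (not isolated)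
Conditions: 9-BBN, THF, 0 °C → rt; NaOH, H2O2, 0 °C → rt
Reagents that add atoms: hydrogen peroxide, OO
Why: Hydroboration–oxidation with 9-BBN gives the anti-Markovnikov primary alcohol with complete regioselectivity.

Step 11
Reactants: 14 3-Ar-propan-1-ol
Product: 15 3-Ar-propanal
Conditions: Dess–Martin periodinane, CH2Cl2, rt
Reagents that add atoms: none
Why: Dess–Martin oxidation stops cleanly at the aldehyde and tolerates the MOM and silyl ethers.

Step 12
Reactants: 15 3-Ar-propanal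
Product: 16 5-Ar-2-(trimethylsilyl)pent-1-en-3-ol (racemic)
Conditions: (1-(trimethylsilyl)vinyl)magnesium bromide, THF, −78 → 0 °C; H2O
Reagents that add atoms: (1-(trimethylsilyl)vinyl)magnesium bromide, C=C([Mg]Br)[Si](C)(C)C
Why: Grignard addition of the α-silylvinyl nucleophile to the unhindered aldehyde, giving a racemic carbinol whose stereocentre is removed by the next oxidation.

Step 13
Reactants: 16 5-Ar-2-(trimethylsilyl)pent-1-en-3-ol
Product: 17 5-Ar-2-(trimethylsilyl)pent-1-en-3-one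
Conditions: Dess–Martin periodinane, CH2Cl2, 0 °C → rt
Reagents that add atoms: none
Why: Dess–Martin oxidation of the allylic alcohol gives the α-silyl vinyl ketone, a non-polymerising Michael acceptor of the Stork–Ganem type.

Step 14
Reactants: 7 tert-butyl{[(1R)-2,2-dimethyl-4-(trimethylsilyloxy)cyclohex-3-en-1-yl]oxy}dimethylsilane; 17 5-Ar-2-(trimethylsilyl)pent-1-en-3-one
Product: 19 (2S,4R)-4-(tert-butyldimethylsilyloxy)-3,3-dimethyl-2-[5-Ar-3-oxo-2-(trimethylsilyl)pentyl]cyclohexan-1-one (both epimers at the silyl-bearing carbon), via lithium enolate 18 (not isolated)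
Conditions: MeLi, THF, 0 °C → rt; then 17, −78 → −40 °C; AcOH, −78 °C
Reagents that add atoms: none
Why: Michael addition (first stage of a Robinson annulation with an α-silyl vinyl ketone), in which the regiodefined lithium enolate attacks the acceptor axially through the half-chair with equatorial OTBS, anti to the pseudo-axial C4 methyl, so the new C5–C6 bond is trans to the C3 silyloxy group (5S in drimane locants); the silyl-bearing carbon forms as a mixture that is erased in step 15.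

Step 15
Reactants: 19 (2S,4R)-4-(tert-butyldimethylsilyloxy)-3,3-dimethyl-2-[5-Ar-3-oxo-2-(trimethylsilyl)pentyl]cyclohexan-1-one
Product: 22 (4aR,6R)-1-(Ar-methyl)-6-(tert-butyldimethylsilyloxy)-5,5-dimethyl-4,4a,5,6,7,8-hexahydronaphthalen-2(3H)-one, via desilylated 1,5-diketone 20 (not isolated), via bicyclic ketol 21 (not isolated)
Conditions: NaOMe (0.3 equiv), MeOH, 0 °C → rt
Reagents that add atoms: none
Why: Methoxide-catalysed protodesilylation and intramolecular aldol condensation (second stage of the Robinson annulation) close ring B as the tetrasubstituted enone, and the hindered neopentyl C5–H is expected not to exchange at or below room temperature before dehydration removes it from the α-position.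

Step 16
Reactants: 22 (4aR,6R)-1-(Ar-methyl)-6-(tert-butyldimethylsilyloxy)-5,5-dimethyl-4,4a,5,6,7,8-hexahydronaphthalen-2(3H)-one
Product: 24 (1R,4aR,6R)-1-(Ar-methyl)-6-(tert-butyldimethylsilyloxy)-1,5,5-trimethyl-3,4,4a,5,6,7-hexahydronaphthalen-2(1H)-one, via potassium dienolate 23 (not isolated)
Conditions: KOtBu (1.2 equiv), THF, 0 °C; MeI, 0 °C → rt
Reagents that add atoms: iodomethane, CI
Why: Deconjugative α-alkylation of the heteroannular dienolate formed by γ-deprotonation at the unhindered C1 methylene, in which MeI attacks C9 axially through a chair-like transition state on the face of the axial H5, so the C9 methyl is cis to H5, the arylmethyl group is equatorial and the alkene moves to C1=C10.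

Step 17
Reactants: 24 (1R,4aR,6R)-1-(Ar-methyl)-6-(tert-butyldimethylsilyloxy)-1,5,5-trimethyl-3,4,4a,5,6,7-hexahydronaphthalen-2(1H)-one
Product: 25 (1S,4aR,6R)-1-(Ar-methyl)-6-(tert-butyldimethylsilyloxy)-1,5,5-trimethyl-2-methylidene-1,2,3,4,4a,5,6,7-octahydronaphthalene
Conditions: Ph3PCH3Br, KOtBu, toluene, 90 °C
Reagents that add atoms: methylenetriphenylphosphorane (from methyltriphenylphosphonium bromide), C=P(c1ccccc1)(c1ccccc1)c1ccccc1
Why: Wittig methylenation with excess ylide at elevated temperature, the usual way to convert ketones flanked by a quaternary carbon into exocyclic alkenes, and no stereocentre is touched.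

Step 18
Reactants: 25 (1S,4aR,6R)-1-(Ar-methyl)-6-(tert-butyldimethylsilyloxy)-1,5,5-trimethyl-2-methylidene-1,2,3,4,4a,5,6,7-octahydronaphthalene
Product: 26 (1S,2R,4aR,6R)-1-(Ar-methyl)-6-(tert-butyldimethylsilyloxy)-1,2,5,5-tetramethyl-1,2,3,4,4a,5,6,7-octahydronaphthalene
Conditions: H2 (4 atm), RhCl(PPh3)3 (10 mol %), benzene, 40 °C
Reagents that add atoms: none
Why: Homogeneous catalytic hydrogenation that reduces only the 1,1-disubstituted exocyclic alkene (the trisubstituted C1=C10 alkene is inert to this catalyst) and delivers hydrogen to the face opposite the axial C9 methyl, giving the equatorial C8 methyl cis to the C9 methyl (8R).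

Step 19
Reactants: 26 (1S,2R,4aR,6R)-1-(Ar-methyl)-6-(tert-butyldimethylsilyloxy)-1,2,5,5-tetramethyl-1,2,3,4,4a,5,6,7-octahydronaphthalene
Product: 27 {4-{[(1S,2R,4aR,6R)-6-hydroxy-1,2,5,5-tetramethyl-1,2,3,4,4a,5,6,7-octahydronaphthalen-1-yl]methyl}-3,5-bis(methoxymethoxy)phenyl}methanol
Conditions: Bu4NF, THF, 50 °C; aqueous work-up
Reagents that add atoms: none
Why: Fluoride-mediated desilylation removes both TBS ethers (heating is needed for the hindered axial secondary ether) and leaves the MOM ethers and the alkene intact.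

Step 20
Reactants: 27 {4-{[(1S,2R,4aR,6R)-6-hydroxy-1,2,5,5-tetramethyl-1,2,3,4,4a,5,6,7-octahydronaphthalen-1-yl]methyl}-3,5-bis(methoxymethoxy)phenyl}methanol
Product: 29 6-(hydroxymethyl)-3-{[(1S,2R,4aR,6R)-6-hydroxy-1,2,5,5-tetramethyl-1,2,3,4,4a,5,6,7-octahydronaphthalen-1-yl]methyl}-2,4-bis(methoxymethoxy)benzaldehyde, via trilithiated arene 28 (not isolated)
Conditions: n-BuLi (5 equiv), TMEDA, THF, 0 °C → rt; DMF, −78 °C → rt; H2O
Reagents that add atoms: N,N-dimethylformamide, CN(C)C=O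
Why: Directed ortho-metalation in which, after both hydroxyls are deprotonated, the benzylic alkoxide and the neighbouring MOM ether together direct lithiation to the only free ring position (the two are equivalent), and DMF formylates the aryllithium.

Step 21
Reactants: 29 6-(hydroxymethyl)-3-{[(1S,2R,4aR,6R)-6-hydroxy-1,2,5,5-tetramethyl-1,2,3,4,4a,5,6,7-octahydronaphthalen-1-yl]methyl}-2,4-bis(methoxymethoxy)benzaldehyde
Product: 30 2,4-dihydroxy-6-(hydroxymethyl)-3-{[(1S,2R,4aR,6R)-6-hydroxy-1,2,5,5-tetramethyl-1,2,3,4,4a,5,6,7-octahydronaphthalen-1-yl]methyl}benzaldehyde (CNP0348277.2)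
Conditions: 3 M HCl (aq), THF, 40 °C
Reagents that add atoms: none
Why: Acid-catalysed acetal hydrolysis of the two aryl MOM ethers in aqueous THF (no alcohol solvent, so the aldehyde is not acetalised), under conditions too mild to protonate the trisubstituted alkene.

**Compound list**
1 | 4-methoxy-2-methylphenol | COc1ccc(O)c(C)c1 | starting material
2 | 4,4-dimethoxy-2-methylcyclohexa-2,5-dien-1-one | COC1(OC)C=CC(=O)C(C)=C1 | intermediate
3 | 4,4-dimethoxy-2-methylcyclohex-2-en-1-one | COC1(OC)CCC(=O)C(C)=C1 | intermediate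
4 | (1R)-4,4-dimethoxy-2-methylcyclohex-2-en-1-ol | COC1(OC)C=C(C)[C@H](O)CC1 | intermediate
5 | tert-butyl{[(1R)-4,4-dimethoxy-2-methylcyclohex-2-en-1-yl]oxy}dimethylsilane | COC1(OC)C=C(C)[C@H](O[Si](C)(C)C(C)(C)C)CC1 | intermediate
6 | (4R)-4-(tert-butyldimethylsilyloxy)-3-methylcyclohex-2-en-1-one | O=C1C=C(C)[C@H](O[Si](C)(C)C(C)(C)C)CC1 | intermediate
7 | tert-butyl{[(1R)-2,2-dimethyl-4-(trimethylsilyloxy)cyclohex-3-en-1-yl]oxy}dimethylsilane | C[Si](C)(C)OC1=CC(C)(C)[C@H](O[Si](C)(C)C(C)(C)C)CC1 | intermediate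
8 | 3,5-dihydroxybenzyl alcohol | OCc1cc(O)cc(O)c1 | starting material
9 | [3,5-bis(methoxymethoxy)phenyl]methanol | COCOc1cc(CO)cc(OCOC)c1 | intermediate
10 | tert-butyl{[3,5-bis(methoxymethoxy)phenyl]methoxy}dimethylsilane | COCOc1cc(CO[Si](C)(C)C(C)(C)C)cc(OCOC)c1 | intermediate
11 | [4-(tert-butyldimethylsilyloxymethyl)-2,6-bis(methoxymethoxy)phenyl]lithium (Ar–Li) | [Li]c1c(OCOC)cc(CO[Si](C)(C)C(C)(C)C)cc1OCOC | intermediate (not isolated)
12 | tert-butyl{[3,5-bis(methoxymethoxy)-4-(prop-2-en-1-yl)phenyl]methoxy}dimethylsilane | C=CCc1c(OCOC)cc(CO[Si](C)(C)C(C)(C)C)cc1OCOC | intermediate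
13 | 9-(3-Ar-propyl)-9-borabicyclo[3.3.1]nonane | C1CC2CCCC(C1)B2CCCc1c(OCOC)cc(CO[Si](C)(C)C(C)(C)C)cc1OCOC | intermediate (not isolated)
14 | 3-Ar-propan-1-ol | OCCCc1c(OCOC)cc(CO[Si](C)(C)C(C)(C)C)cc1OCOC | intermediate
15 | 3-Ar-propanal | O=CCCc1c(OCOC)cc(CO[Si](C)(C)C(C)(C)C)cc1OCOC | intermediate
16 | 5-Ar-2-(trimethylsilyl)pent-1-en-3-ol (racemic) | C=C([Si](C)(C)C)C(O)CCc1c(OCOC)cc(CO[Si](C)(C)C(C)(C)C)cc1OCOC | intermediate
17 | 5-Ar-2-(trimethylsilyl)pent-1-en-3-one | C=C([Si](C)(C)C)C(=O)CCc1c(OCOC)cc(CO[Si](C)(C)C(C)(C)C)cc1OCOC | intermediate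
18 | lithium (4R)-4-(tert-butyldimethylsilyloxy)-3,3-dimethylcyclohex-1-en-1-olate | [Li]OC1=CC(C)(C)[C@H](O[Si](C)(C)C(C)(C)C)CC1 | intermediate (not isolated)
19 | (2S,4R)-4-(tert-butyldimethylsilyloxy)-3,3-dimethyl-2-[5-Ar-3-oxo-2-(trimethylsilyl)pentyl]cyclohexan-1-one (epimers at the silyl-bearing carbon) | C[Si](C)(C)C(C[C@@H]2C(=O)CC[C@@H](O[Si](C)(C)C(C)(C)C)C2(C)C)C(=O)CCc1c(OCOC)cc(CO[Si](C)(C)C(C)(C)C)cc1OCOC | intermediate
20 | (2S,4R)-4-(tert-butyldimethylsilyloxy)-3,3-dimethyl-2-(5-Ar-3-oxopentyl)cyclohexan-1-one | O=C(CC[C@@H]2C(=O)CC[C@@H](O[Si](C)(C)C(C)(C)C)C2(C)C)CCc1c(OCOC)cc(CO[Si](C)(C)C(C)(C)C)cc1OCOC | intermediate (not isolated)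
21 | (4aS,6R)-1-(Ar-methyl)-6-(tert-butyldimethylsilyloxy)-8a-hydroxy-5,5-dimethyl-3,4,4a,5,6,7,8,8a-octahydronaphthalen-2(1H)-one (epimers at C1 and C8a) | O=C1CC[C@@H]2C(O)(C1Cc3c(OCOC)cc(CO[Si](C)(C)C(C)(C)C)cc3OCOC)CC[C@@H](O[Si](C)(C)C(C)(C)C)C2(C)C | intermediate (not isolated)
22 | (4aR,6R)-1-(Ar-methyl)-6-(tert-butyldimethylsilyloxy)-5,5-dimethyl-4,4a,5,6,7,8-hexahydronaphthalen-2(3H)-one | O=C1CC[C@@H]2C(=C1Cc3c(OCOC)cc(CO[Si](C)(C)C(C)(C)C)cc3OCOC)CC[C@@H](O[Si](C)(C)C(C)(C)C)C2(C)C | intermediate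
23 | potassium (4aR,6R)-1-(Ar-methyl)-6-(tert-butyldimethylsilyloxy)-5,5-dimethyl-3,4,4a,5,6,7-hexahydronaphthalen-2-olate | [K]OC1=C(Cc3c(OCOC)cc(CO[Si](C)(C)C(C)(C)C)cc3OCOC)C2=CC[C@@H](O[Si](C)(C)C(C)(C)C)C(C)(C)[C@@H]2CC1 | intermediate (not isolated)
24 | (1R,4aR,6R)-1-(Ar-methyl)-6-(tert-butyldimethylsilyloxy)-1,5,5-trimethyl-3,4,4a,5,6,7-hexahydronaphthalen-2(1H)-one | O=C1CC[C@@H]2C(=CC[C@@H](O[Si](C)(C)C(C)(C)C)C2(C)C)[C@@]1(C)Cc3c(OCOC)cc(CO[Si](C)(C)C(C)(C)C)cc3OCOC | intermediate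
25 | (1S,4aR,6R)-1-(Ar-methyl)-6-(tert-butyldimethylsilyloxy)-1,5,5-trimethyl-2-methylidene-1,2,3,4,4a,5,6,7-octahydronaphthalene | C=C1CC[C@@H]2C(=CC[C@@H](O[Si](C)(C)C(C)(C)C)C2(C)C)[C@@]1(C)Cc3c(OCOC)cc(CO[Si](C)(C)C(C)(C)C)cc3OCOC | intermediate
26 | (1S,2R,4aR,6R)-1-(Ar-methyl)-6-(tert-butyldimethylsilyloxy)-1,2,5,5-tetramethyl-1,2,3,4,4a,5,6,7-octahydronaphthalene | C[C@@H]1CC[C@@H]2C(=CC[C@@H](O[Si](C)(C)C(C)(C)C)C2(C)C)[C@@]1(C)Cc3c(OCOC)cc(CO[Si](C)(C)C(C)(C)C)cc3OCOC | intermediate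
27 | {4-{[(1S,2R,4aR,6R)-6-hydroxy-1,2,5,5-tetramethyl-1,2,3,4,4a,5,6,7-octahydronaphthalen-1-yl]methyl}-3,5-bis(methoxymethoxy)phenyl}methanol | C[C@@H]1CC[C@@H]2C(=CC[C@@H](O)C2(C)C)[C@@]1(C)Cc3c(OCOC)cc(CO)cc3OCOC | intermediate
28 | trilithio derivative of 27 (both hydroxyls as lithium alkoxides, aryllithium ortho to CH2OLi) | C[C@@H]1CC[C@@H]2C(=CC[C@@H](O[Li])C2(C)C)[C@@]1(C)Cc3c(OCOC)cc(CO[Li])c([Li])c3OCOC | intermediate (not isolated)
29 | 6-(hydroxymethyl)-3-{[(1S,2R,4aR,6R)-6-hydroxy-1,2,5,5-tetramethyl-1,2,3,4,4a,5,6,7-octahydronaphthalen-1-yl]methyl}-2,4-bis(methoxymethoxy)benzaldehyde | C[C@@H]1CC[C@@H]2C(=CC[C@@H](O)C2(C)C)[C@@]1(C)Cc3c(OCOC)cc(CO)c(C=O)c3OCOC | intermediate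
30 | 2,4-dihydroxy-6-(hydroxymethyl)-3-{[(1S,2R,4aR,6R)-6-hydroxy-1,2,5,5-tetramethyl-1,2,3,4,4a,5,6,7-octahydronaphthalen-1-yl]methyl}benzaldehyde | C[C@@H]1CC[C@@H]2C(=CC[C@@H](O)C2(C)C)[C@@]1(C)Cc1c(O)cc(CO)c(C=O)c1O | target

**Totals and risks**

Total step count: 21. Longest linear sequence: 15 steps (8 → 30, steps 7–21). The ring A branch (steps 1–6) joins at step 14.

Most likely to fail, first: step 14. The hindered enolate may add sluggishly to the sensitive α-silyl enone, or the kinetic C5 configuration may erode on the way to 22. The fallback replaces the anionic Michael by a Lewis-acid Mukaiyama–Michael reaction and an enamine aldol. It sets out from aldehyde 15 (with enol ether 7) and comes back at enone 22. Vinylmagnesium bromide adds to 15 to give 5-Ar-pent-1-en-3-ol F1. Dess–Martin oxidation gives the unsilylated vinyl ketone 5-Ar-pent-1-en-3-one F2. F2 and 7 combine under Sc(OTf)3 catalysis (CH2Cl2, −78 °C) to give the silyl enol ether adduct (2S,4R)-4-(tert-butyldimethylsilyloxy)-3,3-dimethyl-2-[5-Ar-3-(trimethylsilyloxy)pent-2-en-1-yl]cyclohexan-1-one F3, whose hydrolysis on work-up gives diketone 20. Cyclodehydration of 20 with pyrrolidine/AcOH in toluene at 60 °C, which is expected to spare C5, returns to 22.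

Second: step 16. Methylation may go to oxygen or C7, the dienolate may form toward C5, or the wrong face may be attacked. The fallback makes the C9–CH3 bond by cyclopropanation instead of enolate alkylation. It sets out from 22 and comes back at 24. KOtBu then TMSCl gives the heteroannular dienol ether {[(4aR,6R)-1-(Ar-methyl)-6-(tert-butyldimethylsilyloxy)-5,5-dimethyl-3,4,4a,5,6,7-hexahydronaphthalen-2-yl]oxy}trimethylsilane F4. Simmons–Smith cyclopropanation (Et2Zn, CH2I2, CH2Cl2, 0 °C) of the electron-rich enol-ether double bond from the axial α-face gives the C8,C9-methano siloxycyclopropane F5. NaOH/MeOH cleaves the trimethylsilyl ether and opens the cyclopropanol to the α-methyl ketone 24.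

Third: step 18. The hindered exocyclic alkene may react slowly, or face and chemoselectivity may be incomplete. The fallback replaces hydrogenation by hydroboration and radical deoxygenation. It sets out from 25 and comes back at 26. 9-BBN adds only to the exocyclic alkene, from the face opposite the axial C9 methyl, to give the B-alkyl-9-borabicyclo[3.3.1]nonane F6. NaOH/H2O2 gives [(1S,2R,4aR,6R)-1-(Ar-methyl)-6-(tert-butyldimethylsilyloxy)-1,5,5-trimethyl-1,2,3,4,4a,5,6,7-octahydronaphthalen-2-yl]methanol F7. I2/PPh3/imidazole gives the corresponding iodomethyl compound F8, and Bu3SnH/AIBN (benzene, 80 °C) reduces it to 26.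

Further compounds
F1 | step 14 | 5-Ar-pent-1-en-3-ol (racemic) | C=CC(O)CCc1c(OCOC)cc(CO[Si](C)(C)C(C)(C)C)cc1OCOC
F2 | step 14 | 5-Ar-pent-1-en-3-one | C=CC(=O)CCc1c(OCOC)cc(CO[Si](C)(C)C(C)(C)C)cc1OCOC
F3 | step 14 | (2S,4R)-4-(tert-butyldimethylsilyloxy)-3,3-dimethyl-2-[5-Ar-3-(trimethylsilyloxy)pent-2-en-1-yl]cyclohexan-1-one | C[Si](C)(C)OC(=CC[C@@H]2C(=O)CC[C@@H](O[Si](C)(C)C(C)(C)C)C2(C)C)CCc1c(OCOC)cc(CO[Si](C)(C)C(C)(C)C)cc1OCOC
F4 | step 16 | {[(4aR,6R)-1-(Ar-methyl)-6-(tert-butyldimethylsilyloxy)-5,5-dimethyl-3,4,4a,5,6,7-hexahydronaphthalen-2-yl]oxy}trimethylsilane | C[Si](C)(C)OC1=C(Cc3c(OCOC)cc(CO[Si](C)(C)C(C)(C)C)cc3OCOC)C2=CC[C@@H](O[Si](C)(C)C(C)(C)C)C(C)(C)[C@@H]2CC1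
F5 | step 16 | C8,C9-methano (cyclopropane) adduct of F4 with the CH2 on the α-face, OSiMe3 on C8 | C[Si](C)(C)O[C@@]12CC[C@@H]3C(=CC[C@@H](O[Si](C)(C)C(C)(C)C)C3(C)C)[C@@]1(C2)Cc4c(OCOC)cc(CO[Si](C)(C)C(C)(C)C)cc4OCOC
F6 | step 18 | 9-{[(1S,2R,4aR,6R)-1-(Ar-methyl)-6-(tert-butyldimethylsilyloxy)-1,5,5-trimethyl-1,2,3,4,4a,5,6,7-octahydronaphthalen-2-yl]methyl}-9-borabicyclo[3.3.1]nonane | C1CC2CCCC(C1)B2C[C@@H]1CC[C@@H]2C(=CC[C@@H](O[Si](C)(C)C(C)(C)C)C2(C)C)[C@@]1(C)Cc3c(OCOC)cc(CO[Si](C)(C)C(C)(C)C)cc3OCOC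
F7 | step 18 | [(1S,2R,4aR,6R)-1-(Ar-methyl)-6-(tert-butyldimethylsilyloxy)-1,5,5-trimethyl-1,2,3,4,4a,5,6,7-octahydronaphthalen-2-yl]methanol | OC[C@@H]1CC[C@@H]2C(=CC[C@@H](O[Si](C)(C)C(C)(C)C)C2(C)C)[C@@]1(C)Cc3c(OCOC)cc(CO[Si](C)(C)C(C)(C)C)cc3OCOC
F8 | step 18 | (1S,2R,4aR,6R)-1-(Ar-methyl)-6-(tert-butyldimethylsilyloxy)-2-(iodomethyl)-1,5,5-trimethyl-1,2,3,4,4a,5,6,7-octahydronaphthalene | IC[C@@H]1CC[C@@H]2C(=CC[C@@H](O[Si](C)(C)C(C)(C)C)C2(C)C)[C@@]1(C)Cc3c(OCOC)cc(CO[Si](C)(C)C(C)(C)C)cc3OCOC
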